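**Retrosynthetic overview**

- The target is an all-cis oxolane (O1, C2 aryl, C3 CH2OH, C4 CH(OH)Ar, C5 H2). The carbinol carbon is cut from its aryl group (Felkin–Anh addition of an aryllithium to a C4 carbaldehyde), and that aldehyde plus the C3 CH2OH are tied back into a cis-fused γ-lactone.
- Key disconnection: the O1–C5H2 unit is one molecule of formaldehyde. A (3+2) annulation of formaldehyde with a cyclopropane-fused lactone forms C5–C4 and O1–C2 in one operation.
- Enabling feature: C2 is a benzylic carbon with an oxygenated aryl group (donor site), and C4 is α to a carbon that can be raised to the carboxyl level (acceptor site). The two are 1,3-related across C3, which is the pattern of a donor–acceptor cyclopropane; the cis C3/C4 branches allow the lactone tether, and a geminal ester is a removable extra activator.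
- The cyclopropane comes from coniferaldehyde and dimethyl bromomalonate by iminium-catalysed Michael-initiated ring closure, which sets the absolute configuration.
- Ring order: cyclopropane, then γ-lactone, then oxolane (key step, inversion at the benzylic carbon turns the trans cyclopropane into the 2,3-cis oxolane); the cyclopropane is consumed and the lactone is opened later.

Key step: step 4

Remark: the target is read as the (S)-carbinol on an oxolane whose three ring substituents are all cis; paraformaldehyde is taken as the source of monomeric formaldehyde.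

**Route**

Step 1
Reactants: 1 coniferaldehyde
Product: 2 2-methoxy-4-[(E)-3-oxoprop-1-enyl]phenyl pivalate
Conditions: PivCl, Et3N, DMAP (cat.), CH2Cl2, 0 °C to rt
Reagents that add atoms: pivaloyl chloride, CC(C)(C)C(Cl)=O
Why: DMAP-catalysed acylation of the phenol; the pivalate lowers the donor strength of the aryl group for step 4 and survives borohydride.

Step 2
Reactants: 2 2-methoxy-4-[(E)-3-oxoprop-1-enyl]phenyl pivalate; 3 dimethyl bromomalonate
Product: 4 dimethyl (2S,3R)-2-formyl-3-[3-methoxy-4-(pivaloyloxy)phenyl]cyclopropane-1,1-dicarboxylate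
Conditions: (R)-α,α-diphenylprolinol trimethylsilyl ether (20 mol%), 2,6-lutidine (1.1 equiv), CH2Cl2, 0 °C to rt
Reagents that add atoms: none
Why: Iminium-catalysed Michael-initiated ring closure: the (R)-catalyst shields one face of the iminium ion, bromomalonate adds to the β-carbon from the open face and the enamine displaces bromide (3-exo-tet), which should set both centres trans as (2S,3R), the mirror image of the (2R,3S) series known for the (S)-catalyst with cinnamaldehydes.

Step 3
Reactants: 4 dimethyl (2S,3R)-2-formyl-3-[3-methoxy-4-(pivaloyloxy)phenyl]cyclopropane-1,1-dicarboxylate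
Product: 6 methyl (1R,5S,6R)-6-[3-methoxy-4-(pivaloyloxy)phenyl]-2-oxo-3-oxabicyclo[3.1.0]hexane-1-carboxylate, via hydroxymethyl diester 5 (not isolated)
Conditions: NaBH4, MeOH/CH2Cl2, −20 °C; then p-TsOH (cat.), CH2Cl2, rt
Reagents that add atoms: none
Why: Chemoselective borohydride reduction of the aldehyde followed by acid-catalysed lactonisation onto the only ester that is cis to the new CH2OH; this makes C1 a stereocentre fixed by the cis ring fusion and leaves the aryl group exo.

Step 4
Reactants: 6 methyl (1R,5S,6R)-6-[3-methoxy-4-(pivaloyloxy)phenyl]-2-oxo-3-oxabicyclo[3.1.0]hexane-1-carboxylate; 7 formaldehyde (as paraformaldehyde)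
Product: 9 methyl (1S,5S,6S)-6-[3-methoxy-4-(pivaloyloxy)phenyl]-2-oxo-3,7-dioxabicyclo[3.3.0]octane-1-carboxylate, via oxocarbenium enolate 8 (not isolated)
Conditions: (CH2O)n (3 equiv as CH2O), Sn(OTf)2 (10 mol%; SnCl4 if sluggish), 4 Å MS, ClCH2CH2Cl, rt to 45 °C
Reagents that add atoms: none
Why: Sn(OTf)2 chelates the lactone and ester carbonyls on C1 and polarises the C1–C6 bond, the formaldehyde oxygen attacks benzylic C6 anti to the departing C1 (SN2-like) to give oxocarbenium enolate 8, and after rotation about C5–C6 the enolate carbon adds to the oxocarbenium carbon. The closest known reaction is the Lewis acid catalysed (3+2) annulation of 2-arylcyclopropane-1,1-diesters with aldehydes, which gives tetrahydrofurans with inversion at the donor carbon; formaldehyde is here simply the aldehyde partner. The oxolane ring closes in the C–C bond-forming aldol step, formally a 5-(enolexo)-endo-trig attack on the oxocarbenium ion, as in all such annulations. The new benzylic centre is controlled by stereospecific inversion of the exo cyclopropane, which places the aryl group cis to the CH2O branch on C5, and the new quaternary centre by the existing lactone ring, which allows only cis fusion. The step needs SN2 opening to outrun ionisation to a benzylic cation: the pivalate holds the aryl group near the donor strength of phenyl, and the untouched stereocentre C5 makes any reversible reclosure return the same exo cyclopropane. Attack at C6 and not at C5 follows from the aryl donor.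

Step 5
Reactants: 9 methyl (1S,5S,6S)-6-[3-methoxy-4-(pivaloyloxy)phenyl]-2-oxo-3,7-dioxabicyclo[3.3.0]octane-1-carboxylate
Product: 10 (1S,5S,6S)-6-[3-methoxy-4-(pivaloyloxy)phenyl]-3,7-dioxabicyclo[3.3.0]octan-2-one
Conditions: LiCl (3 equiv), H2O (3 equiv), DMSO, 125 °C
Reagents that add atoms: none
Why: Krapcho dealkoxycarbonylation (chloride SN2 at the methyl group, loss of CO2, protonation of the lactone enolate); the ring-fusion carbon can only be protonated to the cis-fused bicycle, so the lactone carbonyl stays cis to the CH2O branch.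

Step 6
Reactants: 10 (1S,5S,6S)-6-[3-methoxy-4-(pivaloyloxy)phenyl]-3,7-dioxabicyclo[3.3.0]octan-2-one
Product: 11 (3S,4S,5S)-5-(4-hydroxy-3-methoxyphenyl)-4-(hydroxymethyl)-N-methoxy-N-methyloxolane-3-carboxamide
Conditions: MeNH(OMe)·HCl (5 equiv), iPrMgCl (10 equiv), THF, −20 to 0 °C; aq NH4Cl; crude used at once
Reagents that add atoms: N,O-dimethylhydroxylamine hydrochloride, CNOC.Cl
Why: Aminolysis of the lactone by the magnesium amide (Weinreb amide formation) should open the ring with all three ring stereocentres untouched, and the excess reagent also cleaves the aryl pivalate, which is no longer needed.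

Step 7
Reactants: 11 (3S,4S,5S)-5-(4-hydroxy-3-methoxyphenyl)-4-(hydroxymethyl)-N-methoxy-N-methyloxolane-3-carboxamide
Product: 12 (3S,4S,5S)-5-[4-(tert-butyldimethylsilyloxy)-3-methoxyphenyl]-4-[(tert-butyldimethylsilyloxy)methyl]-N-methoxy-N-methyloxolane-3-carboxamide
Conditions: TBSCl (2.5 equiv), imidazole (5 equiv), DMF, 0 °C to rt
Reagents that add atoms: tert-butyldimethylsilyl chloride, CC(C)(C)[Si](C)(C)Cl
Why: Standard silylation of the phenol and the primary alcohol; it blocks relactonisation and gives non-chelating ethers for step 10.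

Step 8
Reactants: 12 (3S,4S,5S)-5-[4-(tert-butyldimethylsilyloxy)-3-methoxyphenyl]-4-[(tert-butyldimethylsilyloxy)methyl]-N-methoxy-N-methyloxolane-3-carboxamide
Product: 13 (3S,4S,5S)-5-[4-(tert-butyldimethylsilyloxy)-3-methoxyphenyl]-4-[(tert-butyldimethylsilyloxy)methyl]oxolane-3-carbaldehyde
Conditions: DIBAL-H (1.3 equiv), THF, −78 °C; Rochelle salt work-up; used crude
Reagents that add atoms: none
Why: DIBAL-H reduction of a Weinreb amide stops at the chelated hemiaminal and releases the aldehyde on work-up; low temperature and immediate use protect the all-cis α-stereocentre.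

Step 9
Reactants: 14 4-bromo-2-methoxyphenol
Product: 15 (4-bromo-2-methoxyphenoxy)(tert-butyl)dimethylsilane
Conditions: TBSCl, imidazole, DMF, rt
Reagents that add atoms: tert-butyldimethylsilyl chloride, CC(C)(C)[Si](C)(C)Cl
Why: Standard phenol silylation, giving an aryl bromide fit for halogen–lithium exchange.

Step 10
Reactants: 13 (3S,4S,5S)-5-[4-(tert-butyldimethylsilyloxy)-3-methoxyphenyl]-4-[(tert-butyldimethylsilyloxy)methyl]oxolane-3-carbaldehyde; 15 (4-bromo-2-methoxyphenoxy)(tert-butyl)dimethylsilane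
Product: 17 (S)-[4-(tert-butyldimethylsilyloxy)-3-methoxyphenyl]{(3S,4S,5S)-5-[4-(tert-butyldimethylsilyloxy)-3-methoxyphenyl]-4-[(tert-butyldimethylsilyloxy)methyl]oxolan-3-yl}methanol, via aryllithium 16 (not isolated)
Conditions: 15 (1.5 equiv), n-BuLi (1.5 equiv), THF, −78 °C; then 13, THF, −78 °C; AcOH quench at −78 °C
Reagents that add atoms: none
Why: Bromine–lithium exchange followed by Felkin–Anh addition to the aldehyde: the ring carbon that bears the cis CH2OTBS branch is the large α-substituent and lies anti to the incoming aryl group, which passes the α-hydrogen, and this should set the carbinol centre as (S); silyl ethers and lithium in THF disfavour chelation, which would give the epimer.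

Step 11
Reactants: 17 (S)-[4-(tert-butyldimethylsilyloxy)-3-methoxyphenyl]{(3S,4S,5S)-5-[4-(tert-butyldimethylsilyloxy)-3-methoxyphenyl]-4-[(tert-butyldimethylsilyloxy)methyl]oxolan-3-yl}methanol
Product: 18 (S)-(4-hydroxy-3-methoxyphenyl)[(3S,4S,5S)-5-(4-hydroxy-3-methoxyphenyl)-4-(hydroxymethyl)oxolan-3-yl]methanol (target)
Conditions: TBAF (3.5 equiv), AcOH (3.5 equiv), THF, 0 °C to rt
Reagents that add atoms: none
Why: Fluoride cleavage of the three silyl ethers under acetic acid buffering; near-neutral conditions avoid ionisation of the two p-hydroxybenzylic C–O bonds.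

**Compound list**

1 | coniferaldehyde, (E)-3-(4-hydroxy-3-methoxyphenyl)prop-2-enal | O=C/C=C/c1ccc(O)c(OC)c1 | starting material
2 | 2-methoxy-4-[(E)-3-oxoprop-1-enyl]phenyl pivalate | O=C/C=C/c1ccc(OC(=O)C(C)(C)C)c(OC)c1 | intermediate
3 | dimethyl bromomalonate | COC(=O)C(Br)C(=O)OC | starting material
4 | dimethyl (2S,3R)-2-formyl-3-[3-methoxy-4-(pivaloyloxy)phenyl]cyclopropane-1,1-dicarboxylate (formyl and aryl trans) | COC(=O)C1(C(=O)OC)[C@@H](c2ccc(OC(=O)C(C)(C)C)c(OC)c2)[C@@H]1C=O | intermediate
5 | dimethyl (2S,3R)-2-(hydroxymethyl)-3-[3-methoxy-4-(pivaloyloxy)phenyl]cyclopropane-1,1-dicarboxylate | COC(=O)C1(C(=O)OC)[C@@H](c2ccc(OC(=O)C(C)(C)C)c(OC)c2)[C@@H]1CO | intermediate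
6 | methyl (1R,5S,6R)-6-[3-methoxy-4-(pivaloyloxy)phenyl]-2-oxo-3-oxabicyclo[3.1.0]hexane-1-carboxylate (aryl exo) | O=C1[C@]2(C(=O)OC)[C@@H](c3ccc(OC(=O)C(C)(C)C)c(OC)c3)[C@@H]2CO1 | intermediate
7 | formaldehyde (used as paraformaldehyde) | C=O | starting material
8 | oxocarbenium enolate zwitterion (tin-bound), O-methylidene oxonium on the benzylic carbon, ester enolate on the lactone α-carbon | C=[O+][C@H](c1ccc(OC(=O)C(C)(C)C)c(OC)c1)[C@@H]2COC(=O)C2=C([O-])OC | intermediate
9 | methyl (1S,5S,6S)-6-[3-methoxy-4-(pivaloyloxy)phenyl]-2-oxo-3,7-dioxabicyclo[3.3.0]octane-1-carboxylate (cis-fused, aryl on the concave face) | O=C1[C@]2(C(=O)OC)CO[C@H](c3ccc(OC(=O)C(C)(C)C)c(OC)c3)[C@@H]2CO1 | intermediate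
10 | (1S,5S,6S)-6-[3-methoxy-4-(pivaloyloxy)phenyl]-3,7-dioxabicyclo[3.3.0]octan-2-one | O=C1[C@@H]2CO[C@H](c3ccc(OC(=O)C(C)(C)C)c(OC)c3)[C@@H]2CO1 | intermediate
11 | (3S,4S,5S)-5-(4-hydroxy-3-methoxyphenyl)-4-(hydroxymethyl)-N-methoxy-N-methyloxolane-3-carboxamide (all-cis) | CON(C)C(=O)[C@@H]1CO[C@H](c2ccc(O)c(OC)c2)[C@@H]1CO | intermediate
12 | (3S,4S,5S)-5-[4-(tert-butyldimethylsilyloxy)-3-methoxyphenyl]-4-[(tert-butyldimethylsilyloxy)methyl]-N-methoxy-N-methyloxolane-3-carboxamide | CON(C)C(=O)[C@@H]1CO[C@H](c2ccc(O[Si](C)(C)C(C)(C)C)c(OC)c2)[C@@H]1CO[Si](C)(C)C(C)(C)C | intermediate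
13 | (3S,4S,5S)-5-[4-(tert-butyldimethylsilyloxy)-3-methoxyphenyl]-4-[(tert-butyldimethylsilyloxy)methyl]oxolane-3-carbaldehyde | O=C[C@@H]1CO[C@H](c2ccc(O[Si](C)(C)C(C)(C)C)c(OC)c2)[C@@H]1CO[Si](C)(C)C(C)(C)C | intermediate
14 | 4-bromo-2-methoxyphenol | COc1cc(Br)ccc1O | starting material
15 | (4-bromo-2-methoxyphenoxy)(tert-butyl)dimethylsilane | COc1cc(Br)ccc1O[Si](C)(C)C(C)(C)C | intermediate
16 | [4-(tert-butyldimethylsilyloxy)-3-methoxyphenyl]lithium | [Li]c1ccc(O[Si](C)(C)C(C)(C)C)c(OC)c1 | intermediate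
17 | (S)-[4-(tert-butyldimethylsilyloxy)-3-methoxyphenyl]{(3S,4S,5S)-5-[4-(tert-butyldimethylsilyloxy)-3-methoxyphenyl]-4-[(tert-butyldimethylsilyloxy)methyl]oxolan-3-yl}methanol | COc1cc([C@@H](O)[C@@H]2CO[C@H](c3ccc(O[Si](C)(C)C(C)(C)C)c(OC)c3)[C@@H]2CO[Si](C)(C)C(C)(C)C)ccc1O[Si](C)(C)C(C)(C)C | intermediate
18 | (S)-(4-hydroxy-3-methoxyphenyl)[(3S,4S,5S)-5-(4-hydroxy-3-methoxyphenyl)-4-(hydroxymethyl)oxolan-3-yl]methanol | COc1cc([C@@H](O)[C@@H]2CO[C@H](c3ccc(O)c(OC)c3)[C@@H]2CO)ccc1O | target

**Step count and risks**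

Total step count: 11. Longest linear sequence: 10 (steps 1 to 8, 10 and 11).

Steps most likely to fail:

1. Step 4. The strained cis-fused closure may be slow, so that ionisation at the benzylic carbon erodes the inversion, or oligomeric formaldehyde may be taken up. The fallback sets out from 4 and comes back at 9: the annulation is run on the monocyclic diester, the substrate class with the closest precedent, and the lactone is closed afterwards. Aldehyde 4 is reduced (NaBH4, MeOH, −40 °C) and alcohol 5 is silylated at once (TBSOTf, 2,6-lutidine, CH2Cl2, −78 °C) to dimethyl (2S,3R)-2-[(tert-butyldimethylsilyloxy)methyl]-3-[3-methoxy-4-(pivaloyloxy)phenyl]cyclopropane-1,1-dicarboxylate F1. Annulation of F1 with formaldehyde 7 (AlCl3 or Sn(OTf)2 cat., CH2Cl2) should give dimethyl (4S,5S)-4-[(tert-butyldimethylsilyloxy)methyl]-5-[3-methoxy-4-(pivaloyloxy)phenyl]oxolane-3,3-dicarboxylate F2, 4,5-cis by the same inversion. TBAF/AcOH and then p-TsOH (cat.) free the alcohol, which should lactonise onto the cis ester to give 9.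

2. Step 10. Facial selectivity of the aryl addition may be poor, or the all-cis aldehyde may epimerise at its α-carbon before it is trapped. The fallback sets out from 12 and comes back at 17: aryllithium 16 is added to Weinreb amide 12 (THF, −78 °C) to give [4-(tert-butyldimethylsilyloxy)-3-methoxyphenyl]{(3S,4S,5S)-5-[4-(tert-butyldimethylsilyloxy)-3-methoxyphenyl]-4-[(tert-butyldimethylsilyloxy)methyl]oxolan-3-yl}methanone F3. F3 is reduced under reagent control with (R)-2-methyl-CBS-oxazaborolidine and BH3·SMe2 (THF, −30 °C), which should give the (S)-carbinol 17 with the aryl group as the large substituent. Substrate-controlled (Felkin) hydride delivery to F3 would favour the epimer, so the catalyst has to override the substrate bias.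

3. Step 6. Cleavage of the pivalate may be incomplete, the hydroxy amide may relactonise, or the basic amide may epimerise the α-carbon. The fallback sets out from 10 and comes back at 13, and avoids the amide altogether. DIBAL-H (3.5 equiv, CH2Cl2, −78 °C) reduces the lactone and strips the pivalate to give (1S,5S,6S)-6-(4-hydroxy-3-methoxyphenyl)-3,7-dioxabicyclo[3.3.0]octan-2-ol F4 (anomer mixture). Wittig methylenation (Ph3PCH3Br, KOtBu, THF, 0 °C) opens the lactol to 4-[(2S,3S,4S)-4-ethenyl-3-(hydroxymethyl)oxolan-2-yl]-2-methoxyphenol F5. Silylation (TBSCl, imidazole, DMF) gives tert-butyl{[(2S,3S,4S)-2-[4-(tert-butyldimethylsilyloxy)-3-methoxyphenyl]-4-ethenyloxolan-3-yl]methoxy}dimethylsilane F6. Cleavage of the alkene (O3, CH2Cl2/MeOH, −78 °C, then Me2S; or OsO4 cat., NaIO4, 2,6-lutidine) gives aldehyde 13.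

**Further compounds**

F1 | step 4 | dimethyl (2S,3R)-2-[(tert-butyldimethylsilyloxy)methyl]-3-[3-methoxy-4-(pivaloyloxy)phenyl]cyclopropane-1,1-dicarboxylate | COC(=O)C1(C(=O)OC)[C@@H](c2ccc(OC(=O)C(C)(C)C)c(OC)c2)[C@@H]1CO[Si](C)(C)C(C)(C)C
F2 | step 4 | dimethyl (4S,5S)-4-[(tert-butyldimethylsilyloxy)methyl]-5-[3-methoxy-4-(pivaloyloxy)phenyl]oxolane-3,3-dicarboxylate | COC(=O)C1(C(=O)OC)CO[C@H](c2ccc(OC(=O)C(C)(C)C)c(OC)c2)[C@@H]1CO[Si](C)(C)C(C)(C)C
F3 | step 10 | [4-(tert-butyldimethylsilyloxy)-3-methoxyphenyl]{(3S,4S,5S)-5-[4-(tert-butyldimethylsilyloxy)-3-methoxyphenyl]-4-[(tert-butyldimethylsilyloxy)methyl]oxolan-3-yl}methanone | COc1cc(C(=O)[C@@H]2CO[C@H](c3ccc(O[Si](C)(C)C(C)(C)C)c(OC)c3)[C@@H]2CO[Si](C)(C)C(C)(C)C)ccc1O[Si](C)(C)C(C)(C)C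
F4 | step 6 | (1S,5S,6S)-6-(4-hydroxy-3-methoxyphenyl)-3,7-dioxabicyclo[3.3.0]octan-2-ol (anomer mixture) | OC1[C@@H]2CO[C@H](c3ccc(O)c(OC)c3)[C@@H]2CO1
F5 | step 6 | 4-[(2S,3S,4S)-4-ethenyl-3-(hydroxymethyl)oxolan-2-yl]-2-methoxyphenol | C=C[C@@H]1CO[C@H](c2ccc(O)c(OC)c2)[C@@H]1CO
F6 | step 6 | tert-butyl{[(2S,3S,4S)-2-[4-(tert-butyldimethylsilyloxy)-3-methoxyphenyl]-4-ethenyloxolan-3-yl]methoxy}dimethylsilane | C=C[C@@H]1CO[C@H](c2ccc(O[Si](C)(C)C(C)(C)C)c(OC)c2)[C@@H]1CO[Si](C)(C)C(C)(C)C
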